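**Retrosynthetic overview**
1. Target ← C4,C5-diol carrying the C6 angelate (selective C5 isovaleroylation) ← OsO4 on a C4=C5 cycloheptene, anti to the C6 ester; the C11 methyl comes from CuH reduction of a verbenone-type C10=C11 enone.
2. Seven-membered ring (formed last): C2–C3 bond by intramolecular reductive allylation of a C2 cyclobutanone by the diene carried on C6, then radical removal of the C2 hydroxyl.
3. Cyclobutane and six-membered ring (formed first, together): crossed intramolecular [2+2] of a vinylketene with the trisubstituted alkene of an acyclic tetraenoic acid (chain C1/C2 → ring C2/C1, chain C6/C7 → ring C8/C7); the chain C5 silyloxy centre (later the C9 ketone) sets the face, the (6E)-alkene sets C7.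
4. Acyclic acid ← prenal + methyl 3-methylbut-2-enoate (asymmetric vinylogous aldol), SeO2 oxidation of the (E)-methyl, asymmetric addition of a dienylzinc from 2-methylbut-1-en-3-yne.

Assumption: the target is taken exactly as drawn, i.e. (1S,2S,4S,5S,6S,7R,8R,11S) in tricyclo[5.4.0.0(2,8)]undecane numbering (C9 ketone, C6 angelate, C5 isovalerate, C4 OH, C3 CMe2; cyclobutane = C1, C2, C7, C8), which is used for all ring compounds; TBS = tert-butyldimethylsilyl, PMB = 4-methoxybenzyl, TBSO/PMBO = the corresponding ether groups, Cy = cyclohexyl.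

**Step 1**
Reactants: 1 methyl 3-methylbut-2-enoate
Product: 2 tert-butyl[(1-methoxy-3-methylbuta-1,3-dien-1-yl)oxy]dimethylsilane
Conditions: LDA, THF, −78 °C; TBSCl, DMPU, −78 °C to rt
Reagents that add atoms: tert-butyldimethylsilyl chloride CC(C)(C)[Si](C)(C)Cl
Why: Kinetic γ-deprotonation of the senecioate and O-silylation give the cross-conjugated silyl ketene acetal (silyl dienolate formation); no stereocentre is made.

**Step 2**
Reactants: 2 tert-butyl[(1-methoxy-3-methylbuta-1,3-dien-1-yl)oxy]dimethylsilane; 3 3-methylbut-2-enal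
Product: 5 methyl (2E,5S)-5-hydroxy-3,7-dimethylocta-2,6-dienoate, via trichlorosilyl aldolate 4 (not isolated)
Conditions: SiCl4, Denmark binaphthyl bisphosphoramide (2 mol%, enantiomer for Si-face attack), i-Pr2NEt (cat.), CH2Cl2, −78 °C; aqueous work-up
Reagents that add atoms: none
Why: Lewis-base-activated SiCl4 vinylogous Mukaiyama aldol (Denmark type): the chiral phosphoramide-bound silicon cation activates prenal and the dienolate attacks through its γ-carbon on the Si face, setting C5 (S) and returning the (2E)-enoate.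

**Step 3**
Reactants: 5 methyl (2E,5S)-5-hydroxy-3,7-dimethylocta-2,6-dienoate
Product: 6 methyl (2E,5S)-3,7-dimethyl-5-(TBSO)octa-2,6-dienoate
Conditions: TBSCl, imidazole, DMF, rt
Reagents that add atoms: tert-butyldimethylsilyl chloride CC(C)(C)[Si](C)(C)Cl
Why: Standard silylation of the secondary allylic alcohol (protection), leaving the stereocentre untouched.

**Step 4**
Reactants: 6 methyl (2E,5S)-3,7-dimethyl-5-(TBSO)octa-2,6-dienoate
Product: 7 methyl (2E,5S,6E)-3,7-dimethyl-8-oxo-5-(TBSO)octa-2,6-dienoate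
Conditions: SeO2, pyridine (cat.), 1,4-dioxane, 75 °C
Reagents that add atoms: selenium dioxide O=[Se]=O
Why: Riley allylic oxidation (ene reaction then [2,3]-shift) is selective for the (E)-methyl of the electron-rich trisubstituted alkene, the conjugated C2=C3 being deactivated, and gives the (6E)-enal.

**Step 5**
Reactants: 7 methyl (2E,5S,6E)-3,7-dimethyl-8-oxo-5-(TBSO)octa-2,6-dienoate; 8 2-methylbut-1-en-3-yne
Product: 11 methyl (2E,5S,6E,8R,9E)-8-hydroxy-3,7,11-trimethyl-5-(TBSO)dodeca-2,6,9,11-tetraenoate, via dienylborane 9 (not isolated), via dienylzinc 10 (not isolated)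
Conditions: 8, Cy2BH, toluene, 0 °C; Et2Zn, −78 °C; (+)-MIB (10 mol%), 7, −30 to 0 °C; aq. NH4Cl
Reagents that add atoms: none
Why: Oppolzer-type sequence (alkyne hydroboration, boron-to-zinc exchange, amino-alcohol-catalysed alkenylzinc addition): (+)-MIB directs the dienyl group to the Re face of the aldehyde, setting C8 (R), and the organozinc leaves the ester untouched.

**Step 6**
Reactants: 11 methyl (2E,5S,6E,8R,9E)-8-hydroxy-3,7,11-trimethyl-5-(TBSO)dodeca-2,6,9,11-tetraenoate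
Product: 12 methyl (2E,5S,6E,8R,9E)-3,7,11-trimethyl-8-(PMBO)-5-(TBSO)dodeca-2,6,9,11-tetraenoate
Conditions: NaH, PMBCl, TBAI (cat.), THF/DMF, 0 °C to rt
Reagents that add atoms: 4-methoxybenzyl chloride COc1ccc(CCl)cc1
Why: Williamson etherification of the sodium alkoxide; basic conditions avoid ionising the doubly allylic carbinol.

**Step 7**
Reactants: 12 methyl (2E,5S,6E,8R,9E)-3,7,11-trimethyl-8-(PMBO)-5-(TBSO)dodeca-2,6,9,11-tetraenoate
Product: 13 (2E,5S,6E,8R,9E)-3,7,11-trimethyl-8-(PMBO)-5-(TBSO)dodeca-2,6,9,11-tetraenoic acid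
Conditions: LiOH, THF/MeOH/H2O, 40 °C; dilute HCl to pH 4, 0 °C
Reagents that add atoms: lithium hydroxide [Li+].[OH-]
Why: Saponification of the methyl ester; the silyl and benzyl ethers are stable to hydroxide.

**Step 8 (key step)**
Reactants: 13 (2E,5S,6E,8R,9E)-3,7,11-trimethyl-8-(PMBO)-5-(TBSO)dodeca-2,6,9,11-tetraenoic acid
Product: 16 (1R,2S,5R,7R)-7-methyl-4-methylidene-2-(TBSO)-7-[(1R,2E)-4-methyl-1-(PMBO)penta-2,4-dien-1-yl]bicyclo[3.1.1]heptan-6-one, via acid chloride 14 (not isolated), via vinylketene 15 (not isolated)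
Conditions: 1-chloro-N,N,2-trimethylprop-1-en-1-amine, CH2Cl2, 0 °C; slow addition to Et3N, toluene, 110 °C (5 mM)
Reagents that add atoms: none
Why: Intramolecular vinylketene–alkene [2+2] cycloaddition (Snider type): γ-dehydrochlorination gives the vinylketene, whose carbonyl carbon bonds to the less substituted chain C6 and whose α-carbon bonds to the disubstituted C7, so the crossed bicyclo[3.1.1]heptan-6-one forms with both rings at once; A(1,3) strain between the C5 silyloxy centre and the cis C7 methyl fixes the attacked face (ring C1, C5, C7 and the absolute sense), and suprafacial addition to the (6E)-alkene puts the methyl syn and the side chain anti to the three-carbon bridge.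

**Step 9**
Reactants: 16 (1R,2S,5R,7R)-7-methyl-4-methylidene-2-(TBSO)-7-[(1R,2E)-4-methyl-1-(PMBO)penta-2,4-dien-1-yl]bicyclo[3.1.1]heptan-6-one
Product: 18 (1R,2R,6R,7R,8R,9S)-3,3,7-trimethyl-11-methylidene-6-(PMBO)-9-(TBSO)tricyclo[5.4.0.0(2,8)]undec-4-en-2-ol, via silyl ether 17 (not isolated)
Conditions: Cu(OAc)2 (5 mol%), Ph-BPE (6 mol%), (MeO)2MeSiH, THF, rt; K2CO3 (cat.), MeOH
Reagents that add atoms: none
Why: Proposed new method: ligated CuH adds to the terminal 1,1-disubstituted alkene of the diene (H to CH2, creating the second C3 methyl), and the allylcopper (Cu at C5) attacks the strained C2 ketone through a six-membered SE2′ transition state at its gem-dimethyl terminus, which the side chain on C7 can reach only from its own face, so the C2–C3 bond, the quaternary C3, the (Z)-C4=C5 alkene and the seven-membered ring arise together with the hydroxyl forced to the opposite face; the closest known reaction is the intermolecular CuH-catalysed allylation of ketones with 1,3-dienes.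

**Step 10**
Reactants: 18 (1R,2R,6R,7R,8R,9S)-3,3,7-trimethyl-11-methylidene-6-(PMBO)-9-(TBSO)tricyclo[5.4.0.0(2,8)]undec-4-en-2-ol
Product: 19 methyl (1R,2R,6R,7R,8R,9S)-3,3,7-trimethyl-11-methylidene-6-(PMBO)-9-(TBSO)tricyclo[5.4.0.0(2,8)]undec-4-en-2-yl oxalate
Conditions: KHMDS, THF, −78 °C; ClC(O)CO2Me, −78 to 0 °C
Reagents that add atoms: methyl chlorooxoacetate COC(=O)C(=O)Cl
Why: Acylation of the potassium alkoxide of the hindered tertiary cyclobutanol gives the mixed oxalate needed for radical C–O cleavage.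

**Step 11**
Reactants: 19 methyl (1R,2R,6R,7R,8R,9S)-3,3,7-trimethyl-11-methylidene-6-(PMBO)-9-(TBSO)tricyclo[5.4.0.0(2,8)]undec-4-en-2-yl oxalate
Product: 20 (1R,2S,6R,7R,8R,9S)-3,3,7-trimethyl-11-methylidene-6-(PMBO)-9-(TBSO)tricyclo[5.4.0.0(2,8)]undec-4-ene
Conditions: Bu3SnH, AIBN (cat.), toluene, 110 °C
Reagents that add atoms: none
Why: Dolan–MacMillan radical deoxygenation of a tertiary oxalate (stannyl radical addition, fragmentation to the cyclobutyl radical, hydrogen transfer from Bu3SnH); the seven-membered ring holds C3 on one face, so hydrogen can only enter from the other and C2 becomes S.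

**Step 12**
Reactants: 20 (1R,2S,6R,7R,8R,9S)-3,3,7-trimethyl-11-methylidene-6-(PMBO)-9-(TBSO)tricyclo[5.4.0.0(2,8)]undec-4-ene
Product: 21 (1R,2S,6R,7R,8R,9S)-3,3,7-trimethyl-11-methylidene-6-(PMBO)tricyclo[5.4.0.0(2,8)]undec-4-en-9-ol
Conditions: TBAF, THF, 40 °C
Reagents that add atoms: none
Why: Fluoride cleavage of the secondary silyl ether (deprotection).

**Step 13**
Reactants: 21 (1R,2S,6R,7R,8R,9S)-3,3,7-trimethyl-11-methylidene-6-(PMBO)tricyclo[5.4.0.0(2,8)]undec-4-en-9-ol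
Product: 23 (1R,2S,6R,7R,8R)-3,3,7,11-tetramethyl-6-(PMBO)tricyclo[5.4.0.0(2,8)]undeca-4,10-dien-9-one, via exo-methylene ketone 22 (not isolated)
Conditions: DMP, CH2Cl2, 0 °C to rt; DBU, rt
Reagents that add atoms: none
Why: Dess–Martin oxidation to the β,γ-unsaturated ketone, then amine-base isomerisation of the exocyclic alkene into conjugation, gives the verbenone-type enone; the bridgehead C8 cannot enolise.

**Step 14**
Reactants: 23 (1R,2S,6R,7R,8R)-3,3,7,11-tetramethyl-6-(PMBO)tricyclo[5.4.0.0(2,8)]undeca-4,10-dien-9-one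
Product: 24 (1S,2S,6R,7R,8R,11S)-3,3,7,11-tetramethyl-6-(PMBO)tricyclo[5.4.0.0(2,8)]undec-4-en-9-one
Conditions: [(Ph3P)CuH]6, H2O (3 equiv), toluene, rt; aq. NH4Cl
Reagents that add atoms: none
Why: Stryker conjugate reduction: hydride reaches C11 from the side of the C2–H bridge, away from the C7 methyl, so the new methyl centre (11S) ends syn to the quaternary bridge as in cis-verbanone, while the isolated C4=C5 alkene is inert to CuH.

**Step 15**
Reactants: 24 (1S,2S,6R,7R,8R,11S)-3,3,7,11-tetramethyl-6-(PMBO)tricyclo[5.4.0.0(2,8)]undec-4-en-9-one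
Product: 25 (1S,2S,6R,7R,8R,11S)-6-hydroxy-3,3,7,11-tetramethyltricyclo[5.4.0.0(2,8)]undec-4-en-9-one
Conditions: DDQ, CH2Cl2/pH 7 buffer, 0 °C
Reagents that add atoms: none
Why: Oxidative cleavage of the p-methoxybenzyl ether by DDQ (benzylic hydride abstraction, hydrolysis of the hemiacetal).

**Step 16**
Reactants: 25 (1S,2S,6R,7R,8R,11S)-6-hydroxy-3,3,7,11-tetramethyltricyclo[5.4.0.0(2,8)]undec-4-en-9-one
Product: 26 (1S,2S,6R,7R,8R,11S)-3,3,7,11-tetramethyl-9-oxotricyclo[5.4.0.0(2,8)]undec-4-en-6-yl (2Z)-2-methylbut-2-enoate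
Conditions: angelic acid, 2,4,6-trichlorobenzoyl chloride, Et3N, toluene, rt; then 25, 75 °C
Reagents that add atoms: angelic acid C/C=C(/C)C(O)=O
Why: Yamaguchi esterification through the mixed anhydride without DMAP, conditions that acylate hindered alcohols without Z-to-E isomerisation of the angelate.

**Step 17**
Reactants: 26 (1S,2S,6R,7R,8R,11S)-3,3,7,11-tetramethyl-9-oxotricyclo[5.4.0.0(2,8)]undec-4-en-6-yl (2Z)-2-methylbut-2-enoate
Product: 27 (1S,2S,4S,5S,6S,7R,8R,11S)-4,5-dihydroxy-3,3,7,11-tetramethyl-9-oxotricyclo[5.4.0.0(2,8)]undecan-6-yl (2Z)-2-methylbut-2-enoate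
Conditions: OsO4 (5 mol%), NMO, acetone/H2O, 0 °C to rt
Reagents that add atoms: osmium tetroxide O=[Os](=O)(=O)=O; N-methylmorpholine N-oxide C[N+]1([O-])CCOCC1; water O
Why: Upjohn dihydroxylation: OsO4 adds syn to the ring alkene on the face anti to the allylic C6 ester (Kishi model), setting C4 and C5 as a cis-diol trans to the C6 oxygen, while the electron-poor trisubstituted angelate reacts much more slowly.

**Step 18**
Reactants: 27 (1S,2S,4S,5S,6S,7R,8R,11S)-4,5-dihydroxy-3,3,7,11-tetramethyl-9-oxotricyclo[5.4.0.0(2,8)]undecan-6-yl (2Z)-2-methylbut-2-enoate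
Product: 28 (1S,2S,4S,5S,6S,7R,8R,11S)-4-hydroxy-3,3,7,11-tetramethyl-5-[(3-methylbutanoyl)oxy]-9-oxotricyclo[5.4.0.0(2,8)]undecan-6-yl (2Z)-2-methylbut-2-enoate
Conditions: isovaleric anhydride, DMAP (cat.), Et3N, CH2Cl2, −20 to 0 °C
Reagents that add atoms: 3-methylbutanoic anhydride CC(C)CC(=O)OC(=O)CC(C)C
Why: DMAP-catalysed acylation discriminates the C5 hydroxyl from the neopentyl C4 hydroxyl next to the gem-dimethyl carbon.

**Compound list**
1 | methyl 3-methylbut-2-enoate | COC(=O)C=C(C)C | starting material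
2 | tert-butyl[(1-methoxy-3-methylbuta-1,3-dien-1-yl)oxy]dimethylsilane | COC(O[Si](C)(C)C(C)(C)C)=CC(C)=C | intermediate
3 | 3-methylbut-2-enal | CC(C)=CC=O | starting material
4 | methyl (2E,5S)-3,7-dimethyl-5-[(trichlorosilyl)oxy]octa-2,6-dienoate | COC(=O)/C=C(\C)C[C@H](O[Si](Cl)(Cl)Cl)C=C(C)C | intermediate (not isolated)
5 | methyl (2E,5S)-5-hydroxy-3,7-dimethylocta-2,6-dienoate | COC(=O)/C=C(\C)C[C@H](O)C=C(C)C | intermediate
6 | methyl (2E,5S)-3,7-dimethyl-5-(TBSO)octa-2,6-dienoate | COC(=O)/C=C(\C)C[C@H](O[Si](C)(C)C(C)(C)C)C=C(C)C | intermediate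
7 | methyl (2E,5S,6E)-3,7-dimethyl-8-oxo-5-(TBSO)octa-2,6-dienoate | COC(=O)/C=C(\C)C[C@H](O[Si](C)(C)C(C)(C)C)/C=C(\C)C=O | intermediate
8 | 2-methylbut-1-en-3-yne | C#CC(C)=C | starting material
9 | dicyclohexyl[(1E)-3-methylbuta-1,3-dien-1-yl]borane | C=C(C)/C=C/B(C1CCCCC1)C1CCCCC1 | intermediate (not isolated)
10 | ethyl[(1E)-3-methylbuta-1,3-dien-1-yl]zinc | C=C(C)/C=C/[Zn]CC | intermediate (not isolated)
11 | methyl (2E,5S,6E,8R,9E)-8-hydroxy-3,7,11-trimethyl-5-(TBSO)dodeca-2,6,9,11-tetraenoate | COC(=O)/C=C(\C)C[C@H](O[Si](C)(C)C(C)(C)C)/C=C(\C)[C@H](O)/C=C/C(C)=C | intermediate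
12 | methyl (2E,5S,6E,8R,9E)-3,7,11-trimethyl-8-(PMBO)-5-(TBSO)dodeca-2,6,9,11-tetraenoate | COC(=O)/C=C(\C)C[C@H](O[Si](C)(C)C(C)(C)C)/C=C(\C)[C@H](OCc1ccc(OC)cc1)/C=C/C(C)=C | intermediate
13 | (2E,5S,6E,8R,9E)-3,7,11-trimethyl-8-(PMBO)-5-(TBSO)dodeca-2,6,9,11-tetraenoic acid | OC(=O)/C=C(\C)C[C@H](O[Si](C)(C)C(C)(C)C)/C=C(\C)[C@H](OCc1ccc(OC)cc1)/C=C/C(C)=C | intermediate
14 | (2E,5S,6E,8R,9E)-3,7,11-trimethyl-8-(PMBO)-5-(TBSO)dodeca-2,6,9,11-tetraenoyl chloride | ClC(=O)/C=C(\C)C[C@H](O[Si](C)(C)C(C)(C)C)/C=C(\C)[C@H](OCc1ccc(OC)cc1)/C=C/C(C)=C | intermediate (not isolated)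
15 | (5S,6E,8R,9E)-7,11-dimethyl-3-methylidene-8-(PMBO)-5-(TBSO)dodeca-1,6,9,11-tetraen-1-one (vinylketene) | O=C=CC(=C)C[C@H](O[Si](C)(C)C(C)(C)C)/C=C(\C)[C@H](OCc1ccc(OC)cc1)/C=C/C(C)=C | intermediate (not isolated)
16 | (1R,2S,5R,7R)-7-methyl-4-methylidene-2-(TBSO)-7-[(1R,2E)-4-methyl-1-(PMBO)penta-2,4-dien-1-yl]bicyclo[3.1.1]heptan-6-one | O=C1[C@@H]2C(=C)C[C@H](O[Si](C)(C)C(C)(C)C)[C@H]1[C@]2(C)[C@H](OCc1ccc(OC)cc1)/C=C/C(C)=C | intermediate
17 | (1R,2R,6R,7R,8R,9S)-2-{[dimethoxy(methyl)silyl]oxy}-3,3,7-trimethyl-11-methylidene-6-(PMBO)-9-(TBSO)tricyclo[5.4.0.0(2,8)]undec-4-ene | COc1ccc(CO[C@@H]2C=CC(C)(C)[C@@]3(O[Si](C)(OC)OC)[C@@H]4C(=C)C[C@H](O[Si](C)(C)C(C)(C)C)[C@H]3[C@@]42C)cc1 | intermediate (not isolated)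
18 | (1R,2R,6R,7R,8R,9S)-3,3,7-trimethyl-11-methylidene-6-(PMBO)-9-(TBSO)tricyclo[5.4.0.0(2,8)]undec-4-en-2-ol | COc1ccc(CO[C@@H]2C=CC(C)(C)[C@@]3(O)[C@@H]4C(=C)C[C@H](O[Si](C)(C)C(C)(C)C)[C@H]3[C@@]42C)cc1 | intermediate
19 | methyl (1R,2R,6R,7R,8R,9S)-3,3,7-trimethyl-11-methylidene-6-(PMBO)-9-(TBSO)tricyclo[5.4.0.0(2,8)]undec-4-en-2-yl oxalate | COc1ccc(CO[C@@H]2C=CC(C)(C)[C@@]3(OC(=O)C(=O)OC)[C@@H]4C(=C)C[C@H](O[Si](C)(C)C(C)(C)C)[C@H]3[C@@]42C)cc1 | intermediate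
20 | (1R,2S,6R,7R,8R,9S)-3,3,7-trimethyl-11-methylidene-6-(PMBO)-9-(TBSO)tricyclo[5.4.0.0(2,8)]undec-4-ene | COc1ccc(CO[C@@H]2C=CC(C)(C)[C@H]3[C@@H]4C(=C)C[C@H](O[Si](C)(C)C(C)(C)C)[C@H]3[C@@]42C)cc1 | intermediate
21 | (1R,2S,6R,7R,8R,9S)-3,3,7-trimethyl-11-methylidene-6-(PMBO)tricyclo[5.4.0.0(2,8)]undec-4-en-9-ol | COc1ccc(CO[C@@H]2C=CC(C)(C)[C@H]3[C@@H]4C(=C)C[C@H](O)[C@H]3[C@@]42C)cc1 | intermediate
22 | (1R,2S,6R,7R,8R)-3,3,7-trimethyl-11-methylidene-6-(PMBO)tricyclo[5.4.0.0(2,8)]undec-4-en-9-one | COc1ccc(CO[C@@H]2C=CC(C)(C)[C@H]3[C@@H]4C(=C)CC(=O)[C@H]3[C@@]42C)cc1 | intermediate (not isolated)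
23 | (1R,2S,6R,7R,8R)-3,3,7,11-tetramethyl-6-(PMBO)tricyclo[5.4.0.0(2,8)]undeca-4,10-dien-9-one | COc1ccc(CO[C@@H]2C=CC(C)(C)[C@H]3[C@@H]4C(C)=CC(=O)[C@H]3[C@@]42C)cc1 | intermediate
24 | (1S,2S,6R,7R,8R,11S)-3,3,7,11-tetramethyl-6-(PMBO)tricyclo[5.4.0.0(2,8)]undec-4-en-9-one | COc1ccc(CO[C@@H]2C=CC(C)(C)[C@H]3[C@@H]4[C@@H](C)CC(=O)[C@H]3[C@@]42C)cc1 | intermediate
25 | (1S,2S,6R,7R,8R,11S)-6-hydroxy-3,3,7,11-tetramethyltricyclo[5.4.0.0(2,8)]undec-4-en-9-one | O[C@@H]1C=CC(C)(C)[C@H]2[C@@H]3[C@@H](C)CC(=O)[C@H]2[C@@]31C | intermediate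
26 | (1S,2S,6R,7R,8R,11S)-3,3,7,11-tetramethyl-9-oxotricyclo[5.4.0.0(2,8)]undec-4-en-6-yl (2Z)-2-methylbut-2-enoate | C/C=C(/C)C(=O)O[C@@H]1C=CC(C)(C)[C@H]2[C@@H]3[C@@H](C)CC(=O)[C@H]2[C@@]31C | intermediate
27 | (1S,2S,4S,5S,6S,7R,8R,11S)-4,5-dihydroxy-3,3,7,11-tetramethyl-9-oxotricyclo[5.4.0.0(2,8)]undecan-6-yl (2Z)-2-methylbut-2-enoate | C/C=C(/C)C(=O)O[C@@H]1[C@@H](O)[C@@H](O)C(C)(C)[C@H]2[C@@H]3[C@@H](C)CC(=O)[C@H]2[C@@]31C | intermediate
28 | (1S,2S,4S,5S,6S,7R,8R,11S)-4-hydroxy-3,3,7,11-tetramethyl-5-[(3-methylbutanoyl)oxy]-9-oxotricyclo[5.4.0.0(2,8)]undecan-6-yl (2Z)-2-methylbut-2-enoate | C/C=C(/C)C(=O)O[C@@H]1[C@@H](OC(=O)CC(C)C)[C@@H](O)C(C)(C)[C@H]2[C@@H]3[C@@H](C)CC(=O)[C@H]2[C@@]31C | target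

**Step count and risks**
Total steps: 18. Longest linear sequence: 18 steps (1 → 28; compounds 3 and 8 are purchased and enter directly).

The three steps most likely to fail are steps 8, 9 and 17.

Step 8 (ketene [2+2]). The alkene carries allylic oxygen on both sides, so it may be too slow to beat ketene dimerisation, and the C8 centre may oppose the face chosen by C5. The fallback sets out from 13 and comes back at 16; it replaces the ketene by a far more electrophilic keteniminium ion. Acid 13 is coupled with pyrrolidine (EDC, HOBt) to give the pyrrolidine amide F1. Tf2O and 2,4,6-collidine in 1,2-dichloroethane (−20 to 60 °C) convert it by O-triflation and γ-deprotonation into the vinylketeniminium triflate F2. This undergoes the same crossed cycloaddition under the same A(1,3) control to give the cyclobutaniminium triflate F3, and aqueous NaHCO3 hydrolysis returns the route at cyclobutanone 16.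

Step 9 (CuH cyclisation). CuH may reduce the cyclobutanone, the allylcopper may lose the neighbouring PMB-oxide, or the internal alkene may be hydrometallated. The fallback sets out from 7 and comes back at 18; it makes the allyl nucleophile from a defined allylic acetate by palladium/indium umpolung instead of from a diene.
- Enal 7 is treated, under the step-5 conditions, with the alkenylzinc made from purchased 3-methyl-3-(trimethylsilyloxy)but-1-yne, giving the (8R)-allylic alcohol F4.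
- NaH/PMBCl gives the PMB ether F5, and KOSiMe3 in THF cleaves the methyl ester to the acid F6.
- The step-8 conditions lead through the acid chloride F7 and the vinylketene F8 to the silyloxy cyclobutanone F9.
- K2CO3/MeOH frees the tertiary allylic alcohol F10, and Ac2O/DMAP gives the tertiary allylic acetate F11.
- Pd(PPh3)4 and InI in THF turn the acetate into an allylindium, which adds through its gem-dimethyl terminus to the C2 ketone from the side-chain face, returning the route at alcohol 18.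

Step 17 (dihydroxylation). OsO4 may attack the angelate, or face selectivity next to an ester may be low. The fallback sets out from 24 and comes back at 27; the diol is made before the angelate exists. PMB ether 24 is dihydroxylated (OsO4, NMO, anti to the C6 ether) to the diol F12, which is protected with 2-methoxypropene/PPTS as the acetonide F13. DDQ frees the C6 alcohol F14, and the step-16 conditions give the angelate acetonide F15. 80% aqueous acetic acid at 40 °C removes the acetonide and returns the route at diol 27.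

**Further compounds**
F1 | step 8 | (2E,5S,6E,8R,9E)-3,7,11-trimethyl-8-(PMBO)-1-(pyrrolidin-1-yl)-5-(TBSO)dodeca-2,6,9,11-tetraen-1-one | O=C(/C=C(\C)C[C@H](O[Si](C)(C)C(C)(C)C)/C=C(\C)[C@H](OCc1ccc(OC)cc1)/C=C/C(C)=C)N1CCCC1
F2 | step 8 | vinylketeniminium triflate, the N-pyrrolidinium analogue of 15 | C=C(C[C@H](O[Si](C)(C)C(C)(C)C)/C=C(\C)[C@H](OCc1ccc(OC)cc1)/C=C/C(C)=C)C=C=[N+]1CCCC1.[O-]S(=O)(=O)C(F)(F)F
F3 | step 8 | cyclobutaniminium triflate, the N-pyrrolidinium analogue of 16 | C1(=[N+]2CCCC2)[C@@H]3C(=C)C[C@H](O[Si](C)(C)C(C)(C)C)[C@H]1[C@]3(C)[C@H](OCc4ccc(OC)cc4)/C=C/C(C)=C.[O-]S(=O)(=O)C(F)(F)F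
F4 | step 9 | methyl (2E,5S,6E,8R,9E)-8-hydroxy-3,7,11-trimethyl-5-(TBSO)-11-[(trimethylsilyl)oxy]dodeca-2,6,9-trienoate | COC(=O)/C=C(\C)C[C@H](O[Si](C)(C)C(C)(C)C)/C=C(\C)[C@H](O)/C=C/C(C)(C)O[Si](C)(C)C
F5 | step 9 | methyl (2E,5S,6E,8R,9E)-3,7,11-trimethyl-8-(PMBO)-5-(TBSO)-11-[(trimethylsilyl)oxy]dodeca-2,6,9-trienoate | COC(=O)/C=C(\C)C[C@H](O[Si](C)(C)C(C)(C)C)/C=C(\C)[C@H](OCc1ccc(OC)cc1)/C=C/C(C)(C)O[Si](C)(C)C
F6 | step 9 | (2E,5S,6E,8R,9E)-3,7,11-trimethyl-8-(PMBO)-5-(TBSO)-11-[(trimethylsilyl)oxy]dodeca-2,6,9-trienoic acid | OC(=O)/C=C(\C)C[C@H](O[Si](C)(C)C(C)(C)C)/C=C(\C)[C@H](OCc1ccc(OC)cc1)/C=C/C(C)(C)O[Si](C)(C)C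
F7 | step 9 | (2E,5S,6E,8R,9E)-3,7,11-trimethyl-8-(PMBO)-5-(TBSO)-11-[(trimethylsilyl)oxy]dodeca-2,6,9-trienoyl chloride | ClC(=O)/C=C(\C)C[C@H](O[Si](C)(C)C(C)(C)C)/C=C(\C)[C@H](OCc1ccc(OC)cc1)/C=C/C(C)(C)O[Si](C)(C)C
F8 | step 9 | (5S,6E,8R,9E)-7,11-dimethyl-3-methylidene-8-(PMBO)-5-(TBSO)-11-[(trimethylsilyl)oxy]dodeca-1,6,9-trien-1-one (vinylketene) | O=C=CC(=C)C[C@H](O[Si](C)(C)C(C)(C)C)/C=C(\C)[C@H](OCc1ccc(OC)cc1)/C=C/C(C)(C)O[Si](C)(C)C
F9 | step 9 | (1R,2S,5R,7R)-7-methyl-4-methylidene-2-(TBSO)-7-[(1R,2E)-4-methyl-1-(PMBO)-4-[(trimethylsilyl)oxy]pent-2-en-1-yl]bicyclo[3.1.1]heptan-6-one | O=C1[C@@H]2C(=C)C[C@H](O[Si](C)(C)C(C)(C)C)[C@H]1[C@]2(C)[C@H](OCc1ccc(OC)cc1)/C=C/C(C)(C)O[Si](C)(C)C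
F10 | step 9 | (1R,2S,5R,7R)-7-[(1R,2E)-4-hydroxy-4-methyl-1-(PMBO)pent-2-en-1-yl]-7-methyl-4-methylidene-2-(TBSO)bicyclo[3.1.1]heptan-6-one | O=C1[C@@H]2C(=C)C[C@H](O[Si](C)(C)C(C)(C)C)[C@H]1[C@]2(C)[C@H](OCc1ccc(OC)cc1)/C=C/C(C)(C)O
F11 | step 9 | (2E,4R)-2-methyl-4-[(1R,2S,5R,7R)-7-methyl-4-methylidene-6-oxo-2-(TBSO)bicyclo[3.1.1]heptan-7-yl]-4-(PMBO)but-2-en-2-yl... tertiary acetate of F10 (5-[bicycloheptanyl]-2-methyl-5-(PMBO)pent-3-en-2-yl acetate) | O=C1[C@@H]2C(=C)C[C@H](O[Si](C)(C)C(C)(C)C)[C@H]1[C@]2(C)[C@H](OCc1ccc(OC)cc1)/C=C/C(C)(C)OC(C)=O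
F12 | step 17 | (1S,2S,4S,5S,6S,7R,8R,11S)-4,5-dihydroxy-3,3,7,11-tetramethyl-6-(PMBO)tricyclo[5.4.0.0(2,8)]undecan-9-one | COc1ccc(CO[C@@H]2[C@@H](O)[C@@H](O)C(C)(C)[C@H]3[C@@H]4[C@@H](C)CC(=O)[C@H]3[C@@]42C)cc1
F13 | step 17 | 4,5-O-isopropylidene acetal (acetonide) of F12 | COc1ccc(CO[C@@H]2[C@H]5OC(C)(C)O[C@H]5C(C)(C)[C@H]3[C@@H]4[C@@H](C)CC(=O)[C@H]3[C@@]42C)cc1
F14 | step 17 | 6-hydroxy 4,5-acetonide (F13 without the PMB group) | O[C@@H]1[C@H]4OC(C)(C)O[C@H]4C(C)(C)[C@H]2[C@@H]3[C@@H](C)CC(=O)[C@H]2[C@@]31C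
F15 | step 17 | 6-O-[(2Z)-2-methylbut-2-enoyl] 4,5-acetonide (acetonide of 27) | C/C=C(/C)C(=O)O[C@@H]1[C@H]4OC(C)(C)O[C@H]4C(C)(C)[C@H]2[C@@H]3[C@@H](C)CC(=O)[C@H]2[C@@]31C
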